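**Plan**

- Labels: ring A carries the hydroxymethyl carbon C7 on C1, the bridging methylene C8 on C2, OH on C3 and C4, and Br on C5. Ring B is joined to C8 through C1' and carries Br on C3' and OH on C4'.
- Enabling feature: ring B is a para-alkyl ortho-bromophenol, which is the aromatized and once-brominated form of a 4-substituted cyclohex-2-enone.
- Retrosynthesis: remove C3'–Br, dearomatize ring B, then cut C2'=C3' (aldol condensation) and C1'–C6' (conjugate addition). This leaves a ring A 3-arylpropanal and methyl vinyl ketone. The propanal comes from an allyl group, and the C2–C8 bond from an aromatic Claisen rearrangement.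
- Forward: ring A is bought with its bromine and both oxygens. The allyl group is placed at C2 (steps 1–3), the oxygens are capped as methyl ethers (4–5), the chain becomes the propanal (6–7), ring B is annulated (8), aromatized (9) and brominated (10), and all methyl ethers are removed (11).
- Stereochemistry: the target has no stereocentre. The only one formed on the way (C4 of the cyclohexenone, future C1') is racemic and disappears on aromatization.

Key step: step 8

Remark: 3-bromo-4,5-dihydroxybenzaldehyde, allyl bromide and methyl vinyl ketone are taken to be commercial.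

**Route**

Step 1
Reactants: 1 3-bromo-4,5-dihydroxybenzaldehyde
Product: 2 3-bromo-5-hydroxy-4-methoxybenzaldehyde
Conditions: MeI (1.05 equiv), Li2CO3 (1.1 equiv), DMF, 40 °C
Reagents that add atoms: iodomethane, CI
Why: The 4-OH, para to the formyl group and flanked by bromine, is the more acidic phenol, so a weak base forms essentially only that phenoxide and Williamson O-methylation should occur there, as in the known regioselective 4-O-alkylation of 3,4-dihydroxybenzaldehydes.

Step 2
Reactants: 2 3-bromo-5-hydroxy-4-methoxybenzaldehyde; 3 allyl bromide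
Product: 4 3-bromo-4-methoxy-5-(prop-2-en-1-yloxy)benzaldehyde
Conditions: K2CO3, DMF, rt
Reagents that add atoms: none
Why: Williamson etherification of the remaining phenoxide by an allylic bromide is routine and leaves the aldehyde and the aryl bromide untouched.

Step 3
Reactants: 4 3-bromo-4-methoxy-5-(prop-2-en-1-yloxy)benzaldehyde
Product: 6 5-bromo-3-hydroxy-4-methoxy-2-(prop-2-en-1-yl)benzaldehyde, via ortho-dienone 5 (not isolated)
Conditions: PhNEt2, 195 °C, argon
Reagents that add atoms: none
Why: In this aromatic Claisen rearrangement one ortho position of the allyl ether is blocked by the methoxy group, so the [3,3] shift should deliver the allyl group to the free carbon between oxygen and the formyl group (future C2), after which dienone 5 tautomerizes to the phenol, as known for 3-allyloxy-4-methoxybenzaldehyde.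

Step 4
Reactants: 6 5-bromo-3-hydroxy-4-methoxy-2-(prop-2-en-1-yl)benzaldehyde
Product: 7 [5-bromo-3-hydroxy-4-methoxy-2-(prop-2-en-1-yl)phenyl]methanol
Conditions: NaBH4, MeOH, 0 °C
Reagents that add atoms: none
Why: Borohydride reduction of an aromatic aldehyde gives the benzylic alcohol without touching the terminal alkene or the aryl bromide, and removes the second carbonyl group before the hydroboration and enamine steps.

Step 5
Reactants: 7 [5-bromo-3-hydroxy-4-methoxy-2-(prop-2-en-1-yl)phenyl]methanol
Product: 8 1-bromo-2,3-dimethoxy-5-(methoxymethyl)-4-(prop-2-en-1-yl)benzene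
Conditions: NaH (2.5 equiv), MeI (3 equiv), THF/DMF, 0 °C → rt
Reagents that add atoms: iodomethane, CI
Why: Double Williamson methylation of the phenoxide and the benzylic alkoxide caps both oxygens in one operation as ethers that tolerate borane, amine, enolate and NBS chemistry and that BBr3 removes together at the end.

Step 6
Reactants: 8 1-bromo-2,3-dimethoxy-5-(methoxymethyl)-4-(prop-2-en-1-yl)benzene
Product: 10 3-[4-bromo-2,3-dimethoxy-6-(methoxymethyl)phenyl]propan-1-ol, via B-alkyl-9-BBN adduct 9 (not isolated)
Conditions: 9-BBN, THF, 0 °C → rt; then NaOH aq, H2O2, 0 °C → rt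
Reagents that add atoms: hydrogen peroxide, OO
Why: Hydroboration–oxidation with the bulky 9-BBN places boron on the terminal carbon of the allyl group, and alkaline peroxide converts borane 9 into the primary alcohol with the aryl bromide and ethers intact.

Step 7
Reactants: 10 3-[4-bromo-2,3-dimethoxy-6-(methoxymethyl)phenyl]propan-1-ol
Product: 11 3-[4-bromo-2,3-dimethoxy-6-(methoxymethyl)phenyl]propanal
Conditions: Dess–Martin periodinane, CH2Cl2, 0 °C → rt
Reagents that add atoms: none
Why: Dess–Martin oxidation converts the primary alcohol into the aldehyde under mild conditions without over-oxidation, and the aldehyde is used at once in the annulation.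

Step 8
Reactants: 11 3-[4-bromo-2,3-dimethoxy-6-(methoxymethyl)phenyl]propanal; 12 methyl vinyl ketone
Product: 16 4-{[4-bromo-2,3-dimethoxy-6-(methoxymethyl)phenyl]methyl}cyclohex-2-en-1-one (racemic), via enamine 13 (not isolated), via keto aldehyde 14 (not isolated), via aldol 15 (not isolated)
Conditions: pyrrolidine (1.2 equiv), 4 Å molecular sieves, toluene, 0 °C → rt; methyl vinyl ketone (1.2 equiv), 0 °C → rt; then AcOH/NaOAc/H2O, 90 °C
Reagents that add atoms: none
Why: Condensation of 11 with pyrrolidine gives the E-enamine 13, whose nucleophilic β-carbon (the aldehyde α-carbon, future C1') adds to the terminal carbon of methyl vinyl ketone and forms the C1'–C6' bond, and hydrolysis in the acetate buffer releases keto aldehyde 14. The methyl ketone then enolizes toward its methyl group and attacks the aldehyde carbon in a 6-(enolendo)-exo-trig aldol closure to aldol 15, and loss of water gives the conjugated C2'=C3' double bond of enone 16. The closest known reaction type is the Stork enamine variant of the Robinson annulation, by which unbranched aldehydes such as 3-phenylpropanal and methyl vinyl ketone give 4-substituted cyclohex-2-enones. The one new stereocentre (C4 of the enone, future C1') has no controlling element and forms as a racemate, which does not matter because it becomes an aromatic carbon in step 9. The step needs a single conjugate addition at the aldehyde α-carbon and ring closure in one direction only: the first is secured because all the aldehyde is held as its enamine before the enone is added and the mono-adduct is more hindered, the second because every other enol and carbonyl pairing in 14 would close a four-membered ring. The aryl bromide, the methyl ethers and the benzylic ether of ring A are inert to the amine and to hot acetate buffer.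

Step 9
Reactants: 16 4-{[4-bromo-2,3-dimethoxy-6-(methoxymethyl)phenyl]methyl}cyclohex-2-en-1-one
Product: 20 4-{[4-bromo-2,3-dimethoxy-6-(methoxymethyl)phenyl]methyl}phenol, via selenide 17 (not isolated), via selenoxide 18 (not isolated), via dienone 19 (not isolated)
Conditions: LiN(iPr)2, THF, −78 °C; PhSeCl, −78 °C; aqueous work-up; then mCPBA (1.0 equiv), CH2Cl2, −78 °C; iPr2NH (3 equiv), −78 °C → rt
Reagents that add atoms: none
Why: Kinetic deprotonation at C6 gives the cross-conjugated dienolate, which PhSeCl selenenylates there, and oxidation to selenoxide 18 followed by syn-elimination toward C5 gives the 4-H cyclohexa-2,5-dienone 19, which tautomerizes to the phenol (α-selenenylation and selenoxide elimination, the standard dehydrogenation of ketones), the oxidant being consumed at −78 °C before any phenol exists.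

Step 10
Reactants: 20 4-{[4-bromo-2,3-dimethoxy-6-(methoxymethyl)phenyl]methyl}phenol
Product: 21 2-bromo-4-{[4-bromo-2,3-dimethoxy-6-(methoxymethyl)phenyl]methyl}phenol
Conditions: NBS (1.0 equiv), iPr2NH (10 mol %), CH2Cl2, 0 °C
Reagents that add atoms: N-bromosuccinimide, O=C1CCC(=O)N1Br
Why: In this amine-catalysed electrophilic ortho-bromination of a phenol the para position is blocked and the two ortho carbons are equivalent, so one equivalent of NBS should give a single monobromide, while the only free carbon of the non-phenolic ring A, wedged between bromine and the methoxymethyl group, reacts far more slowly.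

Step 11
Reactants: 21 2-bromo-4-{[4-bromo-2,3-dimethoxy-6-(methoxymethyl)phenyl]methyl}phenol
Product: 23 6-bromo-3-[(3-bromo-4-hydroxyphenyl)methyl]-4-(hydroxymethyl)benzene-1,2-diol, via benzylic bromide 22 (not isolated)
Conditions: BBr3 (6 equiv), CH2Cl2, −78 → 0 °C; ice/H2O; then acetone/H2O, NaHCO3, rt
Reagents that add atoms: water, O
Why: BBr3 ether cleavage removes the two aryl methyl groups and turns the electron-rich benzylic methyl ether into benzylic bromide 22, a para-hydroxybenzyl halide that buffered aqueous acetone should solvolyse to the benzylic alcohol as is known for bromomethyl catechols of this family, while the aryl bromides do not react and the ring B carbons next to the bridge are meta to oxygen and thus poor partners for Friedel–Crafts closure.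

**Compound list**

1 | 3-bromo-4,5-dihydroxybenzaldehyde | O=Cc1cc(O)c(O)c(Br)c1 | starting material
2 | 3-bromo-5-hydroxy-4-methoxybenzaldehyde | COc1c(O)cc(C=O)cc1Br | intermediate
3 | allyl bromide (3-bromoprop-1-ene) | C=CCBr | starting material
4 | 3-bromo-4-methoxy-5-(prop-2-en-1-yloxy)benzaldehyde | COc1c(OCC=C)cc(C=O)cc1Br | intermediate
5 | 3-bromo-4-methoxy-5-oxo-6-(prop-2-en-1-yl)cyclohexa-1,3-diene-1-carbaldehyde (racemic ortho-dienone) | O=CC1=CC(Br)=C(OC)C(=O)C1CC=C | intermediate
6 | 5-bromo-3-hydroxy-4-methoxy-2-(prop-2-en-1-yl)benzaldehyde | COc1c(Br)cc(C=O)c(CC=C)c1O | intermediate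
7 | [5-bromo-3-hydroxy-4-methoxy-2-(prop-2-en-1-yl)phenyl]methanol | COc1c(Br)cc(CO)c(CC=C)c1O | intermediate
8 | 1-bromo-2,3-dimethoxy-5-(methoxymethyl)-4-(prop-2-en-1-yl)benzene | COCc1cc(Br)c(OC)c(OC)c1CC=C | intermediate
9 | 9-{3-[4-bromo-2,3-dimethoxy-6-(methoxymethyl)phenyl]propyl}-9-borabicyclo[3.3.1]nonane | COCc1cc(Br)c(OC)c(OC)c1CCCB1C2CCCC1CCC2 | intermediate
10 | 3-[4-bromo-2,3-dimethoxy-6-(methoxymethyl)phenyl]propan-1-ol | COCc1cc(Br)c(OC)c(OC)c1CCCO | intermediate
11 | 3-[4-bromo-2,3-dimethoxy-6-(methoxymethyl)phenyl]propanal | COCc1cc(Br)c(OC)c(OC)c1CCC=O | intermediate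
12 | methyl vinyl ketone (but-3-en-2-one) | CC(=O)C=C | starting material
13 | 1-{(1E)-3-[4-bromo-2,3-dimethoxy-6-(methoxymethyl)phenyl]prop-1-en-1-yl}pyrrolidine | COCc1cc(Br)c(OC)c(OC)c1C/C=C/N1CCCC1 | intermediate
14 | 2-{[4-bromo-2,3-dimethoxy-6-(methoxymethyl)phenyl]methyl}-5-oxohexanal (racemic) | COCc1cc(Br)c(OC)c(OC)c1CC(C=O)CCC(C)=O | intermediate
15 | 4-{[4-bromo-2,3-dimethoxy-6-(methoxymethyl)phenyl]methyl}-3-hydroxycyclohexan-1-one (racemic, mixture of diastereomers) | COCc1cc(Br)c(OC)c(OC)c1CC1CCC(=O)CC1O | intermediate
16 | 4-{[4-bromo-2,3-dimethoxy-6-(methoxymethyl)phenyl]methyl}cyclohex-2-en-1-one (racemic) | COCc1cc(Br)c(OC)c(OC)c1CC1CCC(=O)C=C1 | intermediate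
17 | 4-{[4-bromo-2,3-dimethoxy-6-(methoxymethyl)phenyl]methyl}-6-(phenylselanyl)cyclohex-2-en-1-one (racemic, mixture of diastereomers) | COCc1cc(Br)c(OC)c(OC)c1CC1CC([Se]c2ccccc2)C(=O)C=C1 | intermediate
18 | 6-(benzeneseleninyl)-4-{[4-bromo-2,3-dimethoxy-6-(methoxymethyl)phenyl]methyl}cyclohex-2-en-1-one (mixture of stereoisomers) | COCc1cc(Br)c(OC)c(OC)c1CC1CC([Se](=O)c2ccccc2)C(=O)C=C1 | intermediate
19 | 4-{[4-bromo-2,3-dimethoxy-6-(methoxymethyl)phenyl]methyl}cyclohexa-2,5-dien-1-one | COCc1cc(Br)c(OC)c(OC)c1CC1C=CC(=O)C=C1 | intermediate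
20 | 4-{[4-bromo-2,3-dimethoxy-6-(methoxymethyl)phenyl]methyl}phenol | COCc1cc(Br)c(OC)c(OC)c1Cc1ccc(O)cc1 | intermediate
21 | 2-bromo-4-{[4-bromo-2,3-dimethoxy-6-(methoxymethyl)phenyl]methyl}phenol | COCc1cc(Br)c(OC)c(OC)c1Cc1ccc(O)c(Br)c1 | intermediate
22 | 6-bromo-3-[(3-bromo-4-hydroxyphenyl)methyl]-4-(bromomethyl)benzene-1,2-diol | BrCc1cc(Br)c(O)c(O)c1Cc1ccc(O)c(Br)c1 | intermediate
23 | 6-bromo-3-[(3-bromo-4-hydroxyphenyl)methyl]-4-(hydroxymethyl)benzene-1,2-diol | OCc1cc(Br)c(O)c(O)c1Cc1ccc(O)c(Br)c1 | target

**Count**

Total steps: 11. Longest linear sequence: 11 steps (1 → 23).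

**Steps most likely to fail**

Step 11. The benzylic position may ionize under BBr3 or during hydrolysis and alkylate an arene instead of being captured by water. This could occur within the molecule onto ring B, or between molecules through the quinone methide. The fallback moves C7 to the aldehyde level before the ethers are cleaved, so that no benzylic leaving group is present. It sets out from 21. Acetylation (Ac2O, pyridine) should give 2-bromo-4-{[4-bromo-2,3-dimethoxy-6-(methoxymethyl)phenyl]methyl}phenyl acetate F1. DDQ in wet CH2Cl2 should then oxidize the para-methoxybenzyl-type methyl ether to 2-bromo-4-[(4-bromo-6-formyl-2,3-dimethoxyphenyl)methyl]phenyl acetate F2, following the known oxidative cleavage of such ethers to the benzaldehyde. BBr3 in CH2Cl2 followed by K2CO3 in MeOH should remove the two methyl groups and the acetate and give 5-bromo-2-[(3-bromo-4-hydroxyphenyl)methyl]-3,4-dihydroxybenzaldehyde F3. Reduction with NaBH4 in THF/H2O at 0 °C brings the sequence back to the route at 23.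

Step 8. Methyl vinyl ketone may polymerize, add twice, or be outrun by self-condensation of the aldehyde. The fallback forms the same two bonds by alkylation and aldol condensation instead of conjugate addition. It sets out from 11. Condensation with cyclohexylamine over molecular sieves should give N-cyclohexyl-3-[4-bromo-2,3-dimethoxy-6-(methoxymethyl)phenyl]propan-1-imine F4. Deprotonation with LiN(iPr)2 in THF and alkylation of the metalloenamine with 2-(2-bromoethyl)-2-methyl-1,3-dioxolane should give N-cyclohexyl-2-{[4-bromo-2,3-dimethoxy-6-(methoxymethyl)phenyl]methyl}-4-(2-methyl-1,3-dioxolan-2-yl)butan-1-imine F5, with the C1'–C6' bond in place. Aqueous HCl in THF hydrolyses the imine and the ketal, and the sequence comes back to the route at keto aldehyde 14, which the acetate buffer of step 8 (or KOH in MeOH) closes to 16.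

Step 9. Enolization may be incomplete or occur at the wrong site, the enolate may be selenenylated twice, or the newly formed phenol may be attacked by selenium by-products. The fallback aromatizes by halogenation and dehydrohalogenation. It sets out from 16. LiN(iPr)2 and Me3SiCl in THF at −78 °C should give [(4-{[4-bromo-2,3-dimethoxy-6-(methoxymethyl)phenyl]methyl}cyclohexa-1,5-dien-1-yl)oxy]trimethylsilane F6. NBS in THF at 0 °C should convert it into 6-bromo-4-{[4-bromo-2,3-dimethoxy-6-(methoxymethyl)phenyl]methyl}cyclohex-2-en-1-one F7. Li2CO3 and LiBr in DMF at 120 °C should eliminate HBr, and tautomerization of the dienone brings the sequence back to the route at 20.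

**Further compounds**

F1 | step 11 | 2-bromo-4-{[4-bromo-2,3-dimethoxy-6-(methoxymethyl)phenyl]methyl}phenyl acetate | CC(=O)Oc1ccc(Cc2c(COC)cc(Br)c(OC)c2OC)cc1Br
F2 | step 11 | 2-bromo-4-[(4-bromo-6-formyl-2,3-dimethoxyphenyl)methyl]phenyl acetate | CC(=O)Oc1ccc(Cc2c(C=O)cc(Br)c(OC)c2OC)cc1Br
F3 | step 11 | 5-bromo-2-[(3-bromo-4-hydroxyphenyl)methyl]-3,4-dihydroxybenzaldehyde | O=Cc1cc(Br)c(O)c(O)c1Cc1ccc(O)c(Br)c1
F4 | step 8 | (E)-N-cyclohexyl-3-[4-bromo-2,3-dimethoxy-6-(methoxymethyl)phenyl]propan-1-imine | COCc1cc(Br)c(OC)c(OC)c1CC/C=N/C1CCCCC1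
F5 | step 8 | (E)-N-cyclohexyl-2-{[4-bromo-2,3-dimethoxy-6-(methoxymethyl)phenyl]methyl}-4-(2-methyl-1,3-dioxolan-2-yl)butan-1-imine (racemic) | COCc1cc(Br)c(OC)c(OC)c1CC(CCC1(C)OCCO1)/C=N/C1CCCCC1
F6 | step 9 | [(4-{[4-bromo-2,3-dimethoxy-6-(methoxymethyl)phenyl]methyl}cyclohexa-1,5-dien-1-yl)oxy]trimethylsilane (racemic) | COCc1cc(Br)c(OC)c(OC)c1CC1CC=C(O[Si](C)(C)C)C=C1
F7 | step 9 | 6-bromo-4-{[4-bromo-2,3-dimethoxy-6-(methoxymethyl)phenyl]methyl}cyclohex-2-en-1-one (racemic, mixture of diastereomers) | COCc1cc(Br)c(OC)c(OC)c1CC1CC(Br)C(=O)C=C1
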